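## Structural features

The target is a benzophenone in which ring A is a phloroglucinol nucleus (C1 benzoyl, C2/C4/C6 hydroxyl, C3 alkyl, C5 hydrogen) and ring B an unsubstituted phenyl, the two joined through the ketone carbon. C3 of ring A carries an oxidised geranyl chain, C1'H2–C2'H(OH)–C3'(=CH2)–C4'H2–C5'H2–C6'H=C7'(CH3)2. The only stereocentre is C2' (R), a secondary allylic carbinol between the benzylic C1' and the 1,1-disubstituted alkene, with no other stereocentre next to it. Fragile groups are the allylic alcohol ortho to two phenols (acid would ionise it or close cyclic ethers onto the phenols), the trisubstituted C6'=C7' alkene (acid, electrophilic oxidants) and the air-sensitive triphenol. The two alkenes also rule out hydrogenolysis and make any late oxidation of the chain unselective. The real difficulty is the union of this chain with C3 of an acylphloroglucinol (mono-C-alkylation between two hydroxyls), together with an R-configured oxygen at C2' beside an exocyclic methylene and the release of three phenols without acid. The key step exploits two facts: C2, C4 and C6 of ring A are at the oxidation level of the carbonyl carbons of a benzoyl-primed tetraketide, and the C2' oxygen stands 1,4 to C2, so that O–C2'–C1'–C3–C2 are the five atoms of a γ-butyrolactone. The target is therefore a constitutional isomer (C23H26O5) of a 3-acyl-γ-butyrolactone, and one Claisen condensation onto that lactone carbonyl closes ring A and sets the alcohol free.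

## Logic of the disconnections

17 to 15 (through 16). In one sentence, the route forms ring A last by a ring-opening Claisen condensation of 15, in which the lactone oxygen becomes the C2' hydroxyl. The bond cut is C1–C2 of ring A, and in the reverse sense C2 is rejoined to the C2' oxygen as a lactone. The cut is made there because C2 is at the acid oxidation level and the C2' oxygen is γ to it. The gain is large: ring A, three phenols and the free alcohol all disappear into one neutral, non-aromatic isomer that needs no protecting group, and the hard C3–C1' bond becomes the α–β bond of a lactone present from the start. The demand on the forward step is that C-acylation at the doubly activated methylene must win over O-acylation and retro-Claisen cleavage, and C2' must survive base.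

15 to 8 and 12 (through 13 and 14). The bond cut joins the acyl carbon on the lactone (future C4) to its methylene (future C5). This divides the chain into a chiral five-ring fragment and an achiral four-carbon unit that carries C5, C6, C1 and the benzoyl group with both carbonyls masked. The forward step must acylate the terminal carbon of 12 under base-free conditions, because C3 of 13 is acidic.

12 to 10 to 9. Only O–Si bonds are cut. 12 is the neutral, doubly masked equivalent of the dianion of 9, and the forward steps need kinetic deprotonation at the methyl group.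

8 to 6 (through 7). The bond cut is C3–CO2H (the future C3–C4 bond of ring A), which is a carboxylation of a lactone enolate. The one-carbon unit is the future C4, and the new C3 centre needs no control.

6 to 5. The bond cut is C3'=CH2, a carbonyl methylenation. The forward step must be non-basic, because C5 of 5 is α to the ketone.

5 to 2 and 3 (through 4). The bond cut is C3'–C4', joining an acyl chloride to a homoprenyl nucleophile. The forward step must stop at the ketone and leave the lactone alone.

2 to 1. This is an activation only. 1 is a chiral-pool acid whose C2 becomes C2' of the target with the same spatial arrangement (R throughout), so the stereocentre is bought and never made or broken.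

## Other disconnections considered

Alternative 1: the first idea is to cut the C2'–O bond and move the alkene back to C2'=C3', which reduces the chain to a geranyl group. Forward, (2,4,6-trihydroxyphenyl)(phenyl)methanone A1 would be C-geranylated to the 3-geranyl compound A2, and a Schenck ene reaction with singlet oxygen would give the allylic hydroperoxide A3 for reduction to the alcohol. The chosen plan is preferred because nothing in the ene step controls C2', and singlet oxygen should not distinguish the C2'=C3' alkene from the C6'=C7' alkene. At C2'=C3' it can also abstract from three allylic positions, the triphenol is itself oxidisable, and geranylation of A1 competes with O-alkylation and double C-alkylation. The route is short on paper, but no selectivity in it is secured by the substrate.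

Alternative 2: cut C2'–C3'. Forward, an asymmetric Nozaki–Hiyama–Kishi coupling (CrCl2, NiCl2 cat., chiral sulfonamide ligand) of the arylacetaldehyde A4 with the alkenyl bromide A5 would give the protected alcohol A6, followed by removal of three methoxymethyl groups. The chosen plan is preferred because A4 still has to be made by C-allylation of a protected ring and oxidative cleavage, so the hard aryl–C1' bond remains. A4 is also an enolisable, electron-rich aldehyde that carries a competing ketone, and facial selectivity at an α-unbranched aldehyde would rest on the ligand alone. The acidic acetal cleavage at the end would expose the ionisable allylic alcohol next to free phenols, and the route needs about ten steps and three protecting groups.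

Alternative 3: keep the skeleton and trace the C2' oxygen back to a 2,3-epoxy alcohol. Forward, Sharpless epoxidation (Ti(OiPr)4, tartrate ester, tBuOOH) of the Z-allylic alcohol A7 would give the epoxy alcohol A8, and conversion of the primary alcohol into the iodide and reductive opening with Zn (1,3-transposition) would give A6. The epoxidation should distinguish the allylic alkene from C6'=C7' and set C2' reliably, which is attractive. The chosen plan is still preferred because A7 needs a geometry-defined trisubstituted alkene with a hydroxymethyl branch attached to the protected ring, which again means C-alkylation of the phloroglucinol. It also needs four further steps and the same acidic deprotection, in a linear sequence of twelve or more steps.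

Key step: step 8

Assumption: C3 of 8, 13, 14 and 15 is carried as a mixture of epimers and the poly-β-carbonyl compounds are drawn in their keto forms, since C3 becomes an aromatic carbon in step 8; 1 is taken as purchasable (it is also the diazotisation product of D-glutamic acid).

## Steps

Step 1
Reactants: 1 (2R)-5-oxooxolane-2-carboxylic acid
Product: 2 (2R)-5-oxooxolane-2-carbonyl chloride
Conditions: (COCl)2, DMF (cat.), CH2Cl2, 0 → 23 °C
Reagents that add atoms: oxalyl chloride, ClC(=O)C(=O)Cl
Why: Standard acid chloride formation through the chloroiminium (Vilsmeier-type) species; the lactone is inert and the stereocentre is not touched in the absence of base.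

Step 2
Reactants: 2 (2R)-5-oxooxolane-2-carbonyl chloride; 3 5-bromo-2-methylpent-2-ene
Product: 5 (5R)-5-(5-methylhex-4-enoyl)oxolan-2-one, via Grignard reagent 4 (not isolated)
Conditions: 3, Mg, THF, 23 → 40 °C; then added to 2, Fe(acac)3 (3 mol %), THF, −78 °C
Reagents that add atoms: none
Why: Iron-catalysed acylation of a Grignard reagent by an acid chloride is much faster at −78 °C than addition to the ketone formed or to the lactone; short contact at low temperature should leave the α-oxygenated stereocentre intact.

Step 3
Reactants: 5 (5R)-5-(5-methylhex-4-enoyl)oxolan-2-one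
Product: 6 (5R)-5-(6-methylhepta-1,5-dien-2-yl)oxolan-2-one
Conditions: Zn, CH2Br2, TiCl4, THF/CH2Cl2, 0 → 23 °C
Reagents that add atoms: dibromomethane, BrCBr
Why: Lombardo–Takai methylenation; the non-basic geminal dimetallic reagent methylenates ketones in the presence of lactones and does not enolise the ketone, so C5 should keep its R configuration.

Step 4
Reactants: 6 (5R)-5-(6-methylhepta-1,5-dien-2-yl)oxolan-2-one
Product: 8 (5R)-5-(6-methylhepta-1,5-dien-2-yl)-2-oxooxolane-3-carboxylic acid, via lithium enolate 7 (not isolated)
Conditions: LiN(iPr)2 (1.1 equiv), THF, −78 °C; CO2 (g), −78 → −20 °C; cold 1 M HCl to pH 3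
Reagents that add atoms: carbon dioxide, O=C=O
Why: Kinetic deprotonation of a γ-lactone at C3 and carboxylation of the enolate is the first stage of the classical α-methylenation of lactones; C3 forms as a mixture of epimers of no consequence, and C5 is not acidic.

Step 5
Reactants: 9 1-phenylbutane-1,3-dione
Product: 10 (3Z)-4-phenyl-4-[(trimethylsilyl)oxy]but-3-en-2-one
Conditions: Me3SiCl, Et3N, pentane, 23 °C; filtration
Reagents that add atoms: chlorotrimethylsilane, C[Si](C)(C)Cl
Why: O-Silylation of the chelated cis-enol of a 1,3-diketone with an amine base; a regioisomeric silyl enol ether would converge on the same dienol ether in step 6.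

Step 6
Reactants: 10 (3Z)-4-phenyl-4-[(trimethylsilyl)oxy]but-3-en-2-one
Product: 12 (1Z)-1-phenyl-1,3-bis[(trimethylsilyl)oxy]buta-1,3-diene, via lithium dienolate 11 (not isolated)
Conditions: LiN(iPr)2 (1.2 equiv), THF, −78 °C; Me3SiCl, −78 → 20 °C
Reagents that add atoms: chlorotrimethylsilane, C[Si](C)(C)Cl
Why: Kinetic deprotonation of the methyl ketone and O-silylation give the 1,3-bis(silyl enol ether), a neutral equivalent of the diketone dianion with both carbonyl groups masked.

Step 7
Reactants: 8 (5R)-5-(6-methylhepta-1,5-dien-2-yl)-2-oxooxolane-3-carboxylic acid; 12 (1Z)-1-phenyl-1,3-bis[(trimethylsilyl)oxy]buta-1,3-diene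
Product: 15 1-[(5R)-5-(6-methylhepta-1,5-dien-2-yl)-2-oxooxolan-3-yl]-5-phenylpentane-1,3,5-trione, via acid chloride 13 (not isolated), via silyl enol ether 14 (not isolated)
Conditions: 8, 1-chloro-N,N,2-trimethylprop-1-en-1-amine, CH2Cl2, 0 °C; then 12, −78 → 20 °C; cold aq. NaHCO3
Reagents that add atoms: none
Why: The neutral chloroenamine makes the malonyl-type acid chloride without HCl; 1,3-bis(silyl enol ethers) are acylated by acid chlorides at the terminal carbon (Mukaiyama-type C-acylation, an established route to 1,3,5-tricarbonyl compounds), and the absence of base avoids deprotonation at C3; aqueous work-up removes the remaining silyl group.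

Step 8
Reactants: 15 1-[(5R)-5-(6-methylhepta-1,5-dien-2-yl)-2-oxooxolan-3-yl]-5-phenylpentane-1,3,5-trione
Product: 17 {2,4,6-trihydroxy-3-[(2R)-2-hydroxy-7-methyl-3-methylideneoct-6-en-1-yl]phenyl}(phenyl)methanone, via cyclohexanetrione 16 (not isolated)
Conditions: Mg(OMe)2 (4 equiv), MeOH/THF, degassed, Ar, 23 → 50 °C; cold 0.5 M HCl to pH 4–5
Reagents that add atoms: none
Why: Mg(OMe)2 turns the 1,3,5-triketone part of 15 into a chelated magnesium enolate, whose benzoyl-flanked carbon (future C1 of ring A) adds to the lactone carbonyl (future C2); the tetrahedral intermediate collapses with acyl–oxygen cleavage, expelling the C2' alkoxide to give trione 16, and threefold enolisation gives 17. The closest known reaction type is the biomimetic Claisen cyclisation of 3,5,7-trioxoalkanoic esters to acylphloroglucinols with magnesium or alkali alkoxides, here with a γ-lactone as the ester, as in ring-opening Dieckmann condensations of keto lactones. Ring A closes by a 6-exo-trig attack (enolexo with respect to the benzoyl enolate), a favoured mode. No stereocentre is created: C2' keeps its R configuration because only the acyl–oxygen bond of the lactone breaks, and the epimeric C3 becomes an aromatic carbon. The step needs C-acylation at the doubly activated methylene in preference to aldol folding, O-acylation and retro-Claisen cleavage. Aldol folding is excluded by the substrate, because the lactone α-carbon already bears C1', so an aldol adduct there would be quaternary, could not aromatise and can only revert. O-Acylation to a 4-hydroxypyran-2-one is reversible under methoxide, which reopens it to a methyl trioxo ester that is itself a Claisen substrate, so that pathway should drain into 17 as well. Chelation by magnesium keeps the ketones enolised and shielded from methoxide, and aromatisation to the magnesium phenoxide makes the C–C bond formation irreversible.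

## Compound list

1 | (2R)-5-oxooxolane-2-carboxylic acid | O=C(O)[C@H]1CCC(=O)O1 | starting material
2 | (2R)-5-oxooxolane-2-carbonyl chloride | O=C(Cl)[C@H]1CCC(=O)O1 | intermediate
3 | 5-bromo-2-methylpent-2-ene | CC(C)=CCCBr | starting material
4 | (4-methylpent-3-en-1-yl)magnesium bromide | CC(C)=CCC[Mg]Br | intermediate
5 | (5R)-5-(5-methylhex-4-enoyl)oxolan-2-one | CC(C)=CCCC(=O)[C@H]1CCC(=O)O1 | intermediate
6 | (5R)-5-(6-methylhepta-1,5-dien-2-yl)oxolan-2-one | C=C(CCC=C(C)C)[C@H]1CCC(=O)O1 | intermediate
7 | lithium (5R)-5-(6-methylhepta-1,5-dien-2-yl)-4,5-dihydrofuran-2-olate | C=C(CCC=C(C)C)[C@H]1CC=C([O-])O1.[Li+] | intermediate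
8 | (5R)-5-(6-methylhepta-1,5-dien-2-yl)-2-oxooxolane-3-carboxylic acid (C3 epimers) | C=C(CCC=C(C)C)[C@H]1CC(C(=O)O)C(=O)O1 | intermediate
9 | 1-phenylbutane-1,3-dione | CC(=O)CC(=O)c1ccccc1 | starting material
10 | (3Z)-4-phenyl-4-[(trimethylsilyl)oxy]but-3-en-2-one | CC(=O)/C=C(\O[Si](C)(C)C)c1ccccc1 | intermediate
11 | lithium (3Z)-4-phenyl-4-[(trimethylsilyl)oxy]buta-1,3-dien-2-olate | C=C([O-])/C=C(\O[Si](C)(C)C)c1ccccc1.[Li+] | intermediate
12 | (1Z)-1-phenyl-1,3-bis[(trimethylsilyl)oxy]buta-1,3-diene | C=C(O[Si](C)(C)C)/C=C(\O[Si](C)(C)C)c1ccccc1 | intermediate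
13 | (5R)-5-(6-methylhepta-1,5-dien-2-yl)-2-oxooxolane-3-carbonyl chloride (C3 epimers) | C=C(CCC=C(C)C)[C@H]1CC(C(=O)Cl)C(=O)O1 | intermediate
14 | (4Z)-1-[(5R)-5-(6-methylhepta-1,5-dien-2-yl)-2-oxooxolan-3-yl]-5-phenyl-5-[(trimethylsilyl)oxy]pent-4-ene-1,3-dione | C=C(CCC=C(C)C)[C@H]1CC(C(=O)CC(=O)/C=C(\O[Si](C)(C)C)c2ccccc2)C(=O)O1 | intermediate
15 | 1-[(5R)-5-(6-methylhepta-1,5-dien-2-yl)-2-oxooxolan-3-yl]-5-phenylpentane-1,3,5-trione (C3 epimers, keto form) | C=C(CCC=C(C)C)[C@H]1CC(C(=O)CC(=O)CC(=O)c2ccccc2)C(=O)O1 | intermediate
16 | 2-benzoyl-4-[(2R)-2-hydroxy-7-methyl-3-methylideneoct-6-en-1-yl]cyclohexane-1,3,5-trione | C=C(CCC=C(C)C)[C@H](O)CC1C(=O)CC(=O)C(C(=O)c2ccccc2)C1=O | intermediate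
17 | {2,4,6-trihydroxy-3-[(2R)-2-hydroxy-7-methyl-3-methylideneoct-6-en-1-yl]phenyl}(phenyl)methanone | C=C(CCC=C(C)C)[C@H](O)Cc1c(O)cc(O)c(C(=O)c2ccccc2)c1O | target

## Step count and least certain steps

Total step count: 8. Longest linear sequence: 6 steps (steps 1, 2, 3, 4, 7, 8 from 1); steps 5 and 6 form the second branch from 9.

**Step 8 (key step).** The chain may be diverted into O-acylation (translactonisation to a pyranone) that does not go on, the lactone carbonyl may be switched off by enolisation at C3, or methoxide may cleave the β-tricarbonyl unit by retro-Claisen reaction. The fallback sets out from 15 and returns at 17. It uses the O-acylation pathway on purpose and runs the Claisen condensation on a protected, acyclic ester. Et3N in CH2Cl2 at 23 °C, followed by a mildly acidic work-up, should translactonise 15 to 4-hydroxy-3-[(2R)-2-hydroxy-7-methyl-3-methylideneoct-6-en-1-yl]-6-(2-oxo-2-phenylethyl)-2H-pyran-2-one F1. Silylation of the liberated alcohol (tBuMe2SiCl, imidazole, DMF; aqueous work-up frees the acidic pyranone hydroxyl again) would give 3-[(2R)-2-[(tert-butyldimethylsilyl)oxy]-7-methyl-3-methylideneoct-6-en-1-yl]-4-hydroxy-6-(2-oxo-2-phenylethyl)-2H-pyran-2-one F2. Mg(OMe)2 in MeOH at reflux, the known ring-opening and Claisen recyclisation of 6-(2-oxoalkyl)-4-hydroxypyran-2-ones through the methyl trioxo ester, should then give {3-[(2R)-2-[(tert-butyldimethylsilyl)oxy]-7-methyl-3-methylideneoct-6-en-1-yl]-2,4,6-trihydroxyphenyl}(phenyl)methanone F3. With the alkoxide capped, relactonisation and hemiketal formation are excluded in that step. Buffered fluoride (Bu4NF, AcOH, THF, 0 °C) would then give 17.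

**Step 7.** The malonyl-type acid chloride may lose HCl to a ketene that dimerises, the dienol ether may be acylated at oxygen or at its central carbon, and the half-acid may decarboxylate during activation. The fallback sets out from 6 and returns at 15, building the chain by classical polyanion acylations in which each new carbonyl is masked as an enolate. Enolate 7 (from 6 with 2 equiv LiN(iPr)2) is C-acylated with N-acetylimidazole to (5R)-3-acetyl-5-(6-methylhepta-1,5-dien-2-yl)oxolan-2-one F4. Its dianion (NaH, then n-BuLi, THF, 0 °C) is acylated at the methyl group with N-methoxy-N-methylacetamide to 1-[(5R)-5-(6-methylhepta-1,5-dien-2-yl)-2-oxooxolan-3-yl]butane-1,3-dione F5. The trianion of F5 (LiN(iPr)2, 3.3 equiv, THF, 0 °C) is benzoylated at the terminal methyl group with methyl benzoate, and a cold, mildly acidic work-up gives 15.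

**Step 3.** The α-oxygenated C–O bond next to the ketone may be cleaved reductively by the low-valent metal mixture, the lactone carbonyl may be attacked, or conversion may stall with this hindered α-branched ketone. The fallback sets out from 5 and returns at 6 by a two-stage Peterson olefination. Me3SiCH2MgCl with CeCl3 (THF, −78 °C) should add to the ketone without enolisation to give (5R)-5-[2-hydroxy-6-methyl-1-(trimethylsilyl)hept-5-en-2-yl]oxolan-2-one F6. Acid-induced anti-elimination (catalytic camphorsulfonic acid, CH2Cl2, 0 °C) should then give 6, because the β-silicon effect makes ionisation of the tertiary alcohol far faster than protonation of the trisubstituted alkene.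

**Step 2.** The Grignard reagent may add twice or attack the lactone, and the α-oxygenated acid chloride may racemise through ketene formation or the ketone through enolisation. The fallback sets out from 1 and returns at 5 by a Fukuyama coupling. 1 is converted with EtSH (N,N'-dicyclohexylcarbodiimide, 4-dimethylaminopyridine cat., CH2Cl2) into S-ethyl (2R)-5-oxooxolane-2-carbothioate F7. 3 is converted by zinc insertion (Zn, LiCl, THF) into (4-methylpent-3-en-1-yl)zinc bromide F8. PdCl2(PPh3)2 (5 mol %) in toluene/THF at 23 °C should couple them to 5, since neither partner is basic enough to enolise the product or reactive enough to add to a ketone or lactone.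

## Further compounds

F1 | step 8 | 4-hydroxy-3-[(2R)-2-hydroxy-7-methyl-3-methylideneoct-6-en-1-yl]-6-(2-oxo-2-phenylethyl)-2H-pyran-2-one | C=C(CCC=C(C)C)[C@H](O)Cc1c(O)cc(CC(=O)c2ccccc2)oc1=O
F2 | step 8 | 3-[(2R)-2-[(tert-butyldimethylsilyl)oxy]-7-methyl-3-methylideneoct-6-en-1-yl]-4-hydroxy-6-(2-oxo-2-phenylethyl)-2H-pyran-2-one | C=C(CCC=C(C)C)[C@H](O[Si](C)(C)C(C)(C)C)Cc1c(O)cc(CC(=O)c2ccccc2)oc1=O
F3 | step 8 | {3-[(2R)-2-[(tert-butyldimethylsilyl)oxy]-7-methyl-3-methylideneoct-6-en-1-yl]-2,4,6-trihydroxyphenyl}(phenyl)methanone | C=C(CCC=C(C)C)[C@H](O[Si](C)(C)C(C)(C)C)Cc1c(O)cc(O)c(C(=O)c2ccccc2)c1O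
F4 | step 7 | (5R)-3-acetyl-5-(6-methylhepta-1,5-dien-2-yl)oxolan-2-one | C=C(CCC=C(C)C)[C@H]1CC(C(C)=O)C(=O)O1
F5 | step 7 | 1-[(5R)-5-(6-methylhepta-1,5-dien-2-yl)-2-oxooxolan-3-yl]butane-1,3-dione | C=C(CCC=C(C)C)[C@H]1CC(C(=O)CC(C)=O)C(=O)O1
F6 | step 3 | (5R)-5-[2-hydroxy-6-methyl-1-(trimethylsilyl)hept-5-en-2-yl]oxolan-2-one | CC(C)=CCCC(O)(C[Si](C)(C)C)[C@H]1CCC(=O)O1
F7 | step 2 | S-ethyl (2R)-5-oxooxolane-2-carbothioate | CCSC(=O)[C@H]1CCC(=O)O1
F8 | step 2 | (4-methylpent-3-en-1-yl)zinc bromide | CC(C)=CCC[Zn]Br
A1 | alternative 1 | (2,4,6-trihydroxyphenyl)(phenyl)methanone | O=C(c1ccccc1)c1c(O)cc(O)cc1O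
A2 | alternative 1 | {3-[(2E)-3,7-dimethylocta-2,6-dien-1-yl]-2,4,6-trihydroxyphenyl}(phenyl)methanone | CC(C)=CCC/C(C)=C/Cc1c(O)cc(O)c(C(=O)c2ccccc2)c1O
A3 | alternative 1 | [3-(2-hydroperoxy-7-methyl-3-methylideneoct-6-en-1-yl)-2,4,6-trihydroxyphenyl](phenyl)methanone (racemic) | C=C(CCC=C(C)C)C(OO)Cc1c(O)cc(O)c(C(=O)c2ccccc2)c1O
A4 | alternative 2 | 2-[3-benzoyl-2,4,6-tris(methoxymethoxy)phenyl]acetaldehyde | O=CCc1c(OCOC)cc(OCOC)c(C(=O)c2ccccc2)c1OCOC
A5 | alternative 2 | 2-bromo-6-methylhepta-1,5-diene | C=C(Br)CCC=C(C)C
A6 | alternative 2 | {3-[(2R)-2-hydroxy-7-methyl-3-methylideneoct-6-en-1-yl]-2,4,6-tris(methoxymethoxy)phenyl}(phenyl)methanone | C=C(CCC=C(C)C)[C@H](O)Cc1c(OCOC)cc(OCOC)c(C(=O)c2ccccc2)c1OCOC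
A7 | alternative 3 | (2Z)-4-[3-benzoyl-2,4,6-tris(methoxymethoxy)phenyl]-2-(4-methylpent-3-en-1-yl)but-2-en-1-ol | CC(C)=CCC/C(CO)=C/Cc1c(OCOC)cc(OCOC)c(C(=O)c2ccccc2)c1OCOC
A8 | alternative 3 | [(2S,3R)-3-{[3-benzoyl-2,4,6-tris(methoxymethoxy)phenyl]methyl}-2-(4-methylpent-3-en-1-yl)oxiran-2-yl]methanol | OC[C@]1(CCC=C(C)C)O[C@@H]1Cc2c(OCOC)cc(OCOC)c(C(=O)c3ccccc3)c2OCOC
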